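**Retrosynthetic overview**
1. Numbering: C1 = ArOCH2; ring C = oxolane (O, C2, C3, C4, C5); C6=C7(CH3)2 = exocyclic isobutenyl group. Rings A/B are the coumarin, bought intact as isofraxidin.
2. Enabling feature: the oxygen of ring C is bound to C5, an allylic carbon whose C6=C7 bond ends in two identical methyl groups. The same oxygen sits on C2, next to the tertiary carbinol C3. Cutting O–C5 as a retro-hydroalkoxylation gives an allene C5=C6=C7Me2 without axial chirality, with the C2 oxygen γ to it, and C2–O/C3–OH fold back into one trans-oxirane.
3. Key disconnection: target ⇒ (2S,3S)-epoxy allene aryl ether + H2O. One pot opens the oxirane at C3 with inversion, frees the C2 hydroxyl and closes O–C5. This creates ring C, the C3 carbinol, the C5 centre and the C6=C7 alkene.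
4. Epoxy allene ⇒ isofraxidin (Mitsunobu, C1–O) + epoxy alcohol ⇒ asymmetric epoxidation of (2E)-3,7-dimethylocta-2,5,6-trien-1-ol ⇒ C4–C5 alkylation of lithiated 3-methylbuta-1,2-diene with an E-allylic bromide (Wittig, iBu2AlH, Appel).
5. Ring order: rings A/B are present from the start, the temporary oxirane forms in step 5, and ring C forms last in step 7 at the expense of the oxirane.

Key step: step 7

Assumption: the facial sense of the tartrate-controlled epoxidation is taken to follow the geraniol series, because the allene is remote from the reacting allylic alcohol.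

**Step 1**
Reactants: 1 (tert-butyldimethylsilyloxy)acetaldehyde; 2 ethyl 2-(triphenyl-λ5-phosphanylidene)propanoate
Product: 3 ethyl (2E)-4-[(tert-butyldimethylsilyl)oxy]-2-methylbut-2-enoate
Conditions: CH2Cl2, 0 → 23 °C
Reagents that add atoms: none
Why: Wittig olefination with a stabilised, α-branched ylide should give the E-trisubstituted enoate, which places C1 and C4 trans across C2=C3.

**Step 2**
Reactants: 3 ethyl (2E)-4-[(tert-butyldimethylsilyl)oxy]-2-methylbut-2-enoate
Product: 4 (2E)-4-[(tert-butyldimethylsilyl)oxy]-2-methylbut-2-en-1-ol
Conditions: iBu2AlH (2.3 equiv), CH2Cl2, −78 °C; aq. potassium sodium tartrate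
Reagents that add atoms: none
Why: The 1,2-reduction of an α,β-unsaturated ester by a dialkylaluminium hydride stops at the allylic alcohol and leaves the silyl ether and the alkene geometry untouched.

**Step 3**
Reactants: 4 (2E)-4-[(tert-butyldimethylsilyl)oxy]-2-methylbut-2-en-1-ol
Product: 5 {[(2E)-4-bromo-3-methylbut-2-en-1-yl]oxy}(tert-butyl)dimethylsilane
Conditions: CBr4, PPh3, CH2Cl2, 0 °C
Reagents that add atoms: carbon tetrabromide, BrC(Br)(Br)Br
Why: In the Appel bromination bromide displaces the oxyphosphonium group by SN2 under neutral conditions, so neither allylic transposition nor desilylation is expected.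

**Step 4**
Reactants: 5 {[(2E)-4-bromo-3-methylbut-2-en-1-yl]oxy}(tert-butyl)dimethylsilane; 6 3-methylbuta-1,2-diene
Product: 9 (2E)-3,7-dimethylocta-2,5,6-trien-1-ol, via allenyllithium 7 (not isolated), via silyl trienyl ether 8 (not isolated)
Conditions: 6, n-BuLi, THF, −78 → −30 °C; 5, DMPU, −78 → 0 °C; then Bu4NF, 0 → 23 °C, same flask
Reagents that add atoms: none
Why: Deprotonation of the allene CH2 terminus and SN2 alkylation of the lithioallene at the primary allylic bromide (the tertiary propargylic terminus of the ambident anion is too hindered) forms C4–C5 with the E-alkene intact, and fluoride desilylation then frees the allylic alcohol.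

**Step 5**
Reactants: 9 (2E)-3,7-dimethylocta-2,5,6-trien-1-ol
Product: 10 [(2S,3S)-3-methyl-3-(4-methylpenta-2,3-dien-1-yl)oxiran-2-yl]methanol
Conditions: Ti(OiPr)4 (10 mol %), L-(+)-diisopropyl tartrate (12 mol %), t-BuOOH (decane), 4 Å MS, CH2Cl2, −20 °C
Reagents that add atoms: tert-butyl hydroperoxide, CC(C)(C)OO
Why: In the Katsuki–Sharpless asymmetric epoxidation the titanium tartrate complex binds the allylic alcohol and, with the L-(+)-tartrate, should deliver oxygen to the face that gives the (2S,3S)-oxirane, which sets C2 finally and C3 provisionally, while the allene has no directing hydroxyl and stays untouched.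

**Step 6**
Reactants: 10 [(2S,3S)-3-methyl-3-(4-methylpenta-2,3-dien-1-yl)oxiran-2-yl]methanol; 11 isofraxidin (7-hydroxy-6,8-dimethoxy-2H-chromen-2-one)
Product: 12 6,8-dimethoxy-7-{[(2S,3S)-3-methyl-3-(4-methylpenta-2,3-dien-1-yl)oxiran-2-yl]methoxy}-2H-chromen-2-one
Conditions: PPh3, DIAD, THF, 0 → 23 °C
Reagents that add atoms: none
Why: The Mitsunobu etherification joins the acidic phenol to the primary, non-stereogenic C1, touches no stereocentre, and its neutral medium avoids epoxide migration.

**Step 7**
Reactants: 12 6,8-dimethoxy-7-{[(2S,3S)-3-methyl-3-(4-methylpenta-2,3-dien-1-yl)oxiran-2-yl]methoxy}-2H-chromen-2-one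
Product: 14 7-{[(2S,3R,5R)-3-hydroxy-3-methyl-5-(2-methylprop-1-en-1-yl)oxolan-2-yl]methoxy}-6,8-dimethoxy-2H-chromen-2-one (target CNP0086110.2), via allenic diol 13 (not isolated)
Conditions: Ph3PAuNTf2 (3 mol %), HClO4 (5 mol %), THF/H2O 10:1, 0 → 23 °C, dark
Reagents that add atoms: water, O
Why: Proposed new method: hydronium ion activates the oxirane and water attacks the tertiary, cation-stabilising C3 from the rear (C2 is deactivated by the adjacent aryloxymethyl group), which gives diol 13 with its C2 hydroxyl set free, and cationic monovalent gold then binds the C5=C6 bond of the allene, the C2 hydroxyl adds to C5 anti to gold, and protodeauration of the C6 vinylgold leaves the C6=C7 isobutenyl group and returns the catalyst. The closest known reaction types are the acid-catalysed anti hydrolysis of trisubstituted epoxides, the gold-catalysed exo-hydroalkoxylation of γ-hydroxyallenes that end in a dimethyl-substituted carbon, and the gold-catalysed domino reaction of epoxy alkynes with water; what is new is their union on an epoxy allene. Ring C closes in the 5-exo-trig mode at C5, while the temporary oxirane is opened in an SN2-like way by the external nucleophile. C2 keeps its C–O bond and its S configuration, C3 is inverted from S to R by the rear-side attack, and C5 is set by the substrate, since the chair-like transition state (O, C2, C3, C4, C5, C6) that leads to 5R has the C1 arm and the C3 hydroxyl pseudo-equatorial and only the C3 methyl pseudo-axial, whereas the 5S epimer needs the flipped chair with both of these groups pseudo-axial. The 5R product, with the isobutenyl group on the ring face opposite to C1 and the C3 methyl, should also be the more stable epimer, so any reversible ionisation of the allylic C5–O bond in the acidic medium works in the same direction. The step needs the secondary C2 hydroxyl to win over the tertiary C3 hydroxyl and over external water at the allene, which the substrate secures because the C3 hydroxyl could only close a four-membered ring at C5 or attack the fully substituted C7 and an intramolecular 5-exo capture outruns bimolecular hydration, while the electron-poor pyranone double bond and the lactone of the coumarin are inert to soft gold and to this dilute acid.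

**Compound list**
1 | (tert-butyldimethylsilyloxy)acetaldehyde | CC(C)(C)[Si](C)(C)OCC=O | starting material
2 | ethyl 2-(triphenyl-λ5-phosphanylidene)propanoate | CCOC(=O)C(C)=P(c1ccccc1)(c1ccccc1)c1ccccc1 | starting material
3 | ethyl (2E)-4-[(tert-butyldimethylsilyl)oxy]-2-methylbut-2-enoate | CCOC(=O)/C(C)=C/CO[Si](C)(C)C(C)(C)C | intermediate
4 | (2E)-4-[(tert-butyldimethylsilyl)oxy]-2-methylbut-2-en-1-ol | CC(C)(C)[Si](C)(C)OC/C=C(\C)CO | intermediate
5 | {[(2E)-4-bromo-3-methylbut-2-en-1-yl]oxy}(tert-butyl)dimethylsilane | CC(C)(C)[Si](C)(C)OC/C=C(\C)CBr | intermediate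
6 | 3-methylbuta-1,2-diene | CC(C)=C=C | starting material
7 | (3-methylbuta-1,2-dien-1-yl)lithium | [Li]C=C=C(C)C | intermediate
8 | tert-butyl{[(2E)-3,7-dimethylocta-2,5,6-trien-1-yl]oxy}dimethylsilane | CC(C)(C)[Si](C)(C)OC/C=C(\C)CC=C=C(C)C | intermediate
9 | (2E)-3,7-dimethylocta-2,5,6-trien-1-ol | OC/C=C(\C)CC=C=C(C)C | intermediate
10 | [(2S,3S)-3-methyl-3-(4-methylpenta-2,3-dien-1-yl)oxiran-2-yl]methanol | OC[C@@H]1O[C@@]1(C)CC=C=C(C)C | intermediate
11 | isofraxidin (7-hydroxy-6,8-dimethoxy-2H-chromen-2-one) | COc1cc2ccc(=O)oc2c(OC)c1O | starting material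
12 | 6,8-dimethoxy-7-{[(2S,3S)-3-methyl-3-(4-methylpenta-2,3-dien-1-yl)oxiran-2-yl]methoxy}-2H-chromen-2-one | COc1cc2ccc(=O)oc2c(OC)c1OC[C@@H]1O[C@@]1(C)CC=C=C(C)C | intermediate
13 | 7-{[(2S,3R)-2,3-dihydroxy-3,7-dimethylocta-5,6-dien-1-yl]oxy}-6,8-dimethoxy-2H-chromen-2-one | COc1cc2ccc(=O)oc2c(OC)c1OC[C@H](O)[C@](CC=C=C(C)C)(C)O | intermediate
14 | 7-{[(2S,3R,5R)-3-hydroxy-3-methyl-5-(2-methylprop-1-en-1-yl)oxolan-2-yl]methoxy}-6,8-dimethoxy-2H-chromen-2-one | COc1cc2ccc(=O)oc2c(OC)c1OC[C@@H]1O[C@@H](C=C(C)C)C[C@@]1(C)O | target

Total step count: 7. Longest linear sequence: 7 steps (1 → 14). Compounds 2, 6 and 11 enter as purchased materials.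

**Steps most likely to fail**

1) Step 7 (key step).
- The two catalytic cycles may run out of step.
- An acid-induced hydride shift could turn the oxirane into a ketone.
- Partial ionisation at C3, possibly with participation of the homoallenyl π bond, could cost stereochemical integrity.
- Gold-catalysed hydration of the allene could run ahead of epoxide opening.
- Facial discrimination at C5 may be too weak.

Fallback, from 12 back to 14, by known chemistry in two separate operations. First, 12 is hydrolysed alone (HClO4 cat., THF/H2O, 0 °C) and the allenic diol 13 is isolated and purified. Then 13 is cyclised in dry benzene with (Ph2PCH2PPh2)(AuCl)2 and the silver salt of 3,3'-bis(2,4,6-triisopropylphenyl)-1,1'-binaphthalene-2,2'-diyl hydrogen phosphate. The antipode of the phosphate that reinforces the substrate bias is used. The tight chiral ion pair then adds reagent control at C5, as known for γ-hydroxyallenes with a dimethyl terminus. This fallback makes no compound outside the list (F0).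

2) Step 4.
- The ambident anion may alkylate through its propargylic terminus.
- The bromide may be attacked in the SN2′ sense.
- Lithium–bromine exchange may lead to dimerisation.

Fallback, from 5 back to 8, builds the allene only after the C–C bond. Copper-catalysed coupling of 5 with commercial tert-butyl 2-methylbut-3-yn-2-yl carbonate (CuBr·SMe2, K2CO3, Bu4NCl, DMF, 23 °C) gives the skipped enyne carbonate F1. Zerovalent palladium (Pd2(dba)3·CHCl3, PBu3) with HCO2NH4 ionises the tertiary propargylic carbonate to an allenylpalladium species. Hydride delivery to that species gives the silyl trienyl ether 8, which is desilylated as in step 4.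

3) Step 6.
- The doubly ortho-substituted phenoxide may capture the oxyphosphonium ion too slowly.
- That would leave room for alkylation of the hydrazide or for epoxide opening.

Fallback, from 9 back to 13, replaces redox condensation and acid hydrolysis by base-only SN2 events.
- Epoxidation of 9 with D-(−)-diisopropyl tartrate gives the (2R,3R)-epoxy alcohol F2.
- Aqueous NaOH/t-BuOH (Payne rearrangement, then hydroxide opening at C1) inverts C2, keeps C3 and gives the (2S,3R)-triol F3.
- Bu2SnO-catalysed tosylation (TsCl, Et3N, CH2Cl2) picks the primary hydroxyl and gives the monotosylate F4.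
- With 11 and K2CO3 in DMF at 60 °C, F4 closes to the terminal epoxide F5, which the phenoxide opens at C1 to give 13.
- Diol 13 is then cyclised with the gold catalyst of step 7, without the acid.

**Further compounds**
F0 | step 7 | none | none
F1 | step 4 | tert-butyl (6E)-8-[(tert-butyldimethylsilyl)oxy]-2,6-dimethyloct-6-en-3-yn-2-yl carbonate | CC(C)(C)[Si](C)(C)OC/C=C(\C)CC#CC(C)(C)OC(=O)OC(C)(C)C
F2 | step 6 | [(2R,3R)-3-methyl-3-(4-methylpenta-2,3-dien-1-yl)oxiran-2-yl]methanol | OC[C@H]1O[C@]1(C)CC=C=C(C)C
F3 | step 6 | (2S,3R)-3,7-dimethylocta-5,6-diene-1,2,3-triol | OC[C@H](O)[C@](CC=C=C(C)C)(C)O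
F4 | step 6 | (2S,3R)-2,3-dihydroxy-3,7-dimethylocta-5,6-dien-1-yl 4-methylbenzenesulfonate | Cc1ccc(cc1)S(=O)(=O)OC[C@H](O)[C@](CC=C=C(C)C)(C)O
F5 | step 6 | (2R)-6-methyl-2-[(2S)-oxiran-2-yl]hepta-4,5-dien-2-ol | O[C@](C)(CC=C=C(C)C)[C@@H]1CO1
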